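**Plan**

- Labels: G is the 5,7-dihydroxyisoflavone half and D the 7-hydroxyisoflavone half; they are joined G-C8 to D-C3'.
- Enabling feature: D ring B is a phenol (C4'-OH) with G-C8 ortho at C3' and its only other substituent, D-C3, para at C1'. A 4-aryl-1-methoxy-3-silyloxybutadiene and a terminal ynone give exactly this 1,2,4-pattern after aromatisation.
- Cuts, in retrosynthetic order: four O–CH3 bonds; D ring C (O1–C2 and C2–C3 to a formyl carbon, C4–C4a to resorcinol); D-C1'–C3 (back to an acetyl group by 1,2-aryl shift); D-C2'–C3' and D-C1'–C6' (cycloaddition); G-C8–CH2 (palladium α-arylation of iodinated genistein trimethyl ether).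
- Forward order: rings A, B and C of G come intact from genistein; D ring B is grown on G-C8 by cycloaddition and aromatisation; D rings C and A are added last from resorcinol and one carbon of DMF.
- Stereochemistry: the target has no stereocentre; the two sp3 carbons of the cycloadduct disappear on aromatisation.

Key step: step 5

Assumption: the target SMILES carries no stereodescriptor, so the G-C8–D-C3' axis is treated as not configurationally fixed and is not controlled.

**Step 1**
Reactants: 1 genistein
Product: 2 5,7-dimethoxy-3-(4-methoxyphenyl)chromen-4-one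
Conditions: Me2SO4 (excess), K2CO3, acetone, reflux
Reagents that add atoms: dimethyl sulfate, COS(=O)(=O)OC
Why: Williamson ether synthesis on all three phenols, with excess reagent and prolonged reflux to methylate the hydrogen-bonded 5-OH as well.

**Step 2**
Reactants: 2 5,7-dimethoxy-3-(4-methoxyphenyl)chromen-4-one
Product: 3 8-iodo-5,7-dimethoxy-3-(4-methoxyphenyl)chromen-4-one
Conditions: I2 (1.05 equiv), CF3CO2Ag, CH2Cl2, 0 °C to rt
Reagents that add atoms: iodine, II
Why: Electrophilic aromatic iodination of the most electron-rich ring (G ring A), which with the 5-oxygen capped should go to C8 (para to 5-OMe, ortho to 7-OMe and O1) and not to C6 between two methoxy groups.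

**Step 3**
Reactants: 3 8-iodo-5,7-dimethoxy-3-(4-methoxyphenyl)chromen-4-one; 4 (E)-1-methoxy-3-(trimethylsilyloxy)buta-1,3-diene
Product: 5 8-[(3E)-4-methoxy-2-oxobut-3-enyl]-5,7-dimethoxy-3-(4-methoxyphenyl)chromen-4-one
Conditions: Pd2(dba)3 (zerovalent palladium), P(t-Bu)3, Bu3SnF, toluene, 85 °C
Reagents that add atoms: none
Why: Fluoride-promoted palladium-catalysed α-arylation of a silyl enol ether, in which Bu3SnF turns 4 into the tin enolate of 4-methoxybut-3-en-2-one (only the terminal CH2 can be arylated) and the bulky, electron-rich phosphine should allow reductive elimination from the doubly ortho-substituted arylpalladium intermediate under base-free conditions that spare the pyranone ring.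

**Step 4**
Reactants: 5 8-[(3E)-4-methoxy-2-oxobut-3-enyl]-5,7-dimethoxy-3-(4-methoxyphenyl)chromen-4-one
Product: 6 8-[(1Z,3E)-4-methoxy-2-(trimethylsilyloxy)buta-1,3-dienyl]-5,7-dimethoxy-3-(4-methoxyphenyl)chromen-4-one
Conditions: Me3SiOSO2CF3, Et3N, Et2O/CH2Cl2, 0 °C; filtered and concentrated under argon, used crude
Reagents that add atoms: trimethylsilyl trifluoromethanesulfonate, C[Si](C)(C)OS(=O)(=O)C(F)(F)F
Why: Soft enolisation and O-silylation of a ketone whose only enolisable position is the benzylic CH2, which should give the Z silyl enol ether (aryl syn to the silyloxy group, away from the vinyl chain) while excess amine keeps the reversible silylation of the chromone carbonyl unproductive.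

**Step 5**
Reactants: 6 8-[(1Z,3E)-4-methoxy-2-(trimethylsilyloxy)buta-1,3-dienyl]-5,7-dimethoxy-3-(4-methoxyphenyl)chromen-4-one; 7 but-3-yn-2-one
Product: 10 8-(5-acetyl-2-hydroxyphenyl)-5,7-dimethoxy-3-(4-methoxyphenyl)chromen-4-one, via silyloxycyclohexadiene cycloadduct 8 (not isolated), via aryl trimethylsilyl ether 9 (not isolated)
Conditions: 7 (3 equiv), toluene, 90 °C, sealed tube; then 1 M HCl, THF, rt
Reagents that add atoms: none
Why: The electron-rich 2-silyloxydiene 6 and the electron-poor alkyne 7 should combine in a thermal, normal-electron-demand Diels–Alder reaction that is concerted but strongly asynchronous, the bond from the aryl-bearing diene terminus to the unsubstituted alkyne carbon running ahead of the bond from the methoxy-bearing terminus to the acyl-bearing carbon. The closest known reaction type is the cycloaddition of 1-methoxy-3-silyloxybutadienes with acetylenic ketones and esters, which gives para-acylphenols after aromatisation. D ring B is closed as a six-membered carbocycle in an intermolecular [4+2] mode, both new bonds (D-C2'–C3' and D-C1'–C6') arising in the one cycloaddition event, after which 8 loses methanol by 1,4-elimination to give 9 and acid cleaves the silyl ether. No stereocentre survives, since the two sp3 carbons of 8 (cis and racemic, from suprafacial addition to a diene whose methoxy and aryl groups both point outwards) become aromatic carbons. The step needs "para" regioselectivity, which the substrate secures by placing the largest HOMO coefficient on the aryl-bearing terminus (β-carbon of the silyl enol ether, reinforced by the 1-methoxy group) and the largest LUMO coefficient on the terminal carbon of the ynone, so that acetyl ends para and the G aryl ortho to the hydroxyl. Steric demand is kept low because the hindered diene carbon attached to G-C8 meets an sp-hybridised CH, and the congested aryl–aryl bond is already in place before the new ring exists.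

**Step 6**
Reactants: 10 8-(5-acetyl-2-hydroxyphenyl)-5,7-dimethoxy-3-(4-methoxyphenyl)chromen-4-one
Product: 11 8-(5-acetyl-2-methoxyphenyl)-5,7-dimethoxy-3-(4-methoxyphenyl)chromen-4-one
Conditions: MeI, K2CO3, DMF, rt to 50 °C
Reagents that add atoms: iodomethane, CI
Why: Williamson ether synthesis that masks the phenol, which trivalent thallium would otherwise oxidise, as a methyl ether that is removed with the others in the last step.

**Step 7**
Reactants: 11 8-(5-acetyl-2-methoxyphenyl)-5,7-dimethoxy-3-(4-methoxyphenyl)chromen-4-one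
Product: 12 methyl 2-{3-[5,7-dimethoxy-3-(4-methoxyphenyl)-4-oxochromen-8-yl]-4-methoxyphenyl}acetate
Conditions: Tl(NO3)3·3H2O (trivalent thallium, 1.1 equiv), MeOH, HClO4 (70%, cat.), rt
Reagents that add atoms: methanol, CO
Why: Oxidative rearrangement of an aryl methyl ketone by oxythallation of its enol and 1,2-shift of the electron-rich 4-methoxyaryl group with loss of monovalent thallium, a reaction that works best with para-alkoxy acetophenones and that 5,7-dimethoxyisoflavones are known to survive.

**Step 8**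
Reactants: 12 methyl 2-{3-[5,7-dimethoxy-3-(4-methoxyphenyl)-4-oxochromen-8-yl]-4-methoxyphenyl}acetate
Product: 13 2-{3-[5,7-dimethoxy-3-(4-methoxyphenyl)-4-oxochromen-8-yl]-4-methoxyphenyl}acetic acid
Conditions: 2 M H2SO4, 1,4-dioxane, 90 °C
Reagents that add atoms: water, O
Why: Acid-catalysed ester hydrolysis, chosen over saponification because hydroxide opens the pyranone ring of isoflavones at C2 whereas aqueous acid leaves the ring and the aryl methyl ethers intact.

**Step 9**
Reactants: 13 2-{3-[5,7-dimethoxy-3-(4-methoxyphenyl)-4-oxochromen-8-yl]-4-methoxyphenyl}acetic acid; 14 resorcinol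
Product: 16 8-[5-(7-hydroxy-4-oxochromen-3-yl)-2-methoxyphenyl]-5,7-dimethoxy-3-(4-methoxyphenyl)chromen-4-one, via 2,4-dihydroxydeoxybenzoin 15 (not isolated)
Conditions: BF3·OEt2, 85 °C; then DMF, MeSO2Cl, 70 °C
Reagents that add atoms: N,N-dimethylformamide, CN(C)C=O
Why: Friedel–Crafts acylation of resorcinol at C4 by the BF3-activated acid gives deoxybenzoin 15, whose methylene is then formylated by the Vilsmeier-type reagent from DMF and MeSO2Cl and closes onto the ortho hydroxyl with loss of dimethylamine, the standard one-pot isoflavone synthesis in which anisole-type methyl ethers survive.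

**Step 10**
Reactants: 16 8-[5-(7-hydroxy-4-oxochromen-3-yl)-2-methoxyphenyl]-5,7-dimethoxy-3-(4-methoxyphenyl)chromen-4-one
Product: 17 8-[2-hydroxy-5-(7-hydroxy-4-oxochromen-3-yl)phenyl]-5,7-dihydroxy-3-(4-hydroxyphenyl)chromen-4-one (CNP0500144.0)
Conditions: BBr3 (excess), CH2Cl2, −78 °C to rt; then H2O
Reagents that add atoms: none
Why: Lewis-acid cleavage of all four aryl methyl ethers by BBr3 (bromide attack on the O-methyl carbon of the borane-complexed ether), a routine final step for isoflavones because the pyranone ring tolerates it.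

**Compound list**

1 | genistein, 5,7-dihydroxy-3-(4-hydroxyphenyl)chromen-4-one | O=c1c(-c2ccc(O)cc2)coc2cc(O)cc(O)c12 | starting material
2 | 5,7-dimethoxy-3-(4-methoxyphenyl)chromen-4-one | COc1ccc(-c2coc3cc(OC)cc(OC)c3c2=O)cc1 | intermediate
3 | 8-iodo-5,7-dimethoxy-3-(4-methoxyphenyl)chromen-4-one | COc1ccc(-c2coc3c(I)c(OC)cc(OC)c3c2=O)cc1 | intermediate
4 | (E)-1-methoxy-3-(trimethylsilyloxy)buta-1,3-diene | CO/C=C/C(=C)O[Si](C)(C)C | starting material
5 | 8-[(3E)-4-methoxy-2-oxobut-3-enyl]-5,7-dimethoxy-3-(4-methoxyphenyl)chromen-4-one | CO/C=C/C(=O)Cc1c(OC)cc(OC)c2c(=O)c(-c3ccc(OC)cc3)coc12 | intermediate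
6 | 8-[(1Z,3E)-4-methoxy-2-(trimethylsilyloxy)buta-1,3-dienyl]-5,7-dimethoxy-3-(4-methoxyphenyl)chromen-4-one | CO/C=C/C(O[Si](C)(C)C)=C/c1c(OC)cc(OC)c2c(=O)c(-c3ccc(OC)cc3)coc12 | intermediate
7 | but-3-yn-2-one | C#CC(C)=O | starting material
8 | 8-[cis-3-acetyl-4-methoxy-6-(trimethylsilyloxy)cyclohexa-2,5-dien-1-yl]-5,7-dimethoxy-3-(4-methoxyphenyl)chromen-4-one, racemic, one enantiomer drawn, not isolated | CO[C@@H]1C=C(O[Si](C)(C)C)[C@H](c2c(OC)cc(OC)c3c(=O)c(-c4ccc(OC)cc4)coc23)C=C1C(C)=O | intermediate
9 | 8-[5-acetyl-2-(trimethylsilyloxy)phenyl]-5,7-dimethoxy-3-(4-methoxyphenyl)chromen-4-one, not isolated | CC(=O)c1ccc(O[Si](C)(C)C)c(-c2c(OC)cc(OC)c3c(=O)c(-c4ccc(OC)cc4)coc23)c1 | intermediate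
10 | 8-(5-acetyl-2-hydroxyphenyl)-5,7-dimethoxy-3-(4-methoxyphenyl)chromen-4-one | CC(=O)c1ccc(O)c(-c2c(OC)cc(OC)c3c(=O)c(-c4ccc(OC)cc4)coc23)c1 | intermediate
11 | 8-(5-acetyl-2-methoxyphenyl)-5,7-dimethoxy-3-(4-methoxyphenyl)chromen-4-one | CC(=O)c1ccc(OC)c(-c2c(OC)cc(OC)c3c(=O)c(-c4ccc(OC)cc4)coc23)c1 | intermediate
12 | methyl 2-{3-[5,7-dimethoxy-3-(4-methoxyphenyl)-4-oxochromen-8-yl]-4-methoxyphenyl}acetate | COC(=O)Cc1ccc(OC)c(-c2c(OC)cc(OC)c3c(=O)c(-c4ccc(OC)cc4)coc23)c1 | intermediate
13 | 2-{3-[5,7-dimethoxy-3-(4-methoxyphenyl)-4-oxochromen-8-yl]-4-methoxyphenyl}acetic acid | OC(=O)Cc1ccc(OC)c(-c2c(OC)cc(OC)c3c(=O)c(-c4ccc(OC)cc4)coc23)c1 | intermediate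
14 | resorcinol, benzene-1,3-diol | Oc1cccc(O)c1 | starting material
15 | 8-{5-[2-(2,4-dihydroxyphenyl)-2-oxoethyl]-2-methoxyphenyl}-5,7-dimethoxy-3-(4-methoxyphenyl)chromen-4-one, not isolated | O=C(Cc1ccc(OC)c(-c2c(OC)cc(OC)c3c(=O)c(-c4ccc(OC)cc4)coc23)c1)c1ccc(O)cc1O | intermediate
16 | 8-[5-(7-hydroxy-4-oxochromen-3-yl)-2-methoxyphenyl]-5,7-dimethoxy-3-(4-methoxyphenyl)chromen-4-one | O=c1c(-c2ccc(OC)c(-c3c(OC)cc(OC)c4c(=O)c(-c5ccc(OC)cc5)coc34)c2)coc2cc(O)ccc12 | intermediate
17 | 8-[2-hydroxy-5-(7-hydroxy-4-oxochromen-3-yl)phenyl]-5,7-dihydroxy-3-(4-hydroxyphenyl)chromen-4-one (CNP0500144.0) | O=c1c(-c2ccc(O)c(-c3c(O)cc(O)c4c(=O)c(-c5ccc(O)cc5)coc34)c2)coc2cc(O)ccc12 | target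

**Step count**

Total: 10 steps. Longest linear sequence: 10 steps, from genistein 1 to 17; compounds 4, 7 and 14 enter as purchased reagents.

**Steps most likely to fail**

Step 3. Transmetalation of the tin dienolate to the doubly ortho-substituted arylpalladium iodide may be slow, so that hydrodeiodination of 3 and fluoride-induced desilylation and oligomerisation of the diene take over. The fallback sets out from 3, comes back at 10, and keeps the cycloaddition. Iodide 3 is coupled at room temperature with the Reformatsky reagent BrZnCH2CO2C(CH3)3 under Pd2(dba)3/P(t-Bu)3 (zerovalent palladium) in THF to give tert-butyl 2-[5,7-dimethoxy-3-(4-methoxyphenyl)-4-oxochromen-8-yl]acetate F1. CF3CO2H in CH2Cl2 should free 2-[5,7-dimethoxy-3-(4-methoxyphenyl)-4-oxochromen-8-yl]acetic acid F2, and (COCl)2 with a drop of DMF should give 2-[5,7-dimethoxy-3-(4-methoxyphenyl)-4-oxochromen-8-yl]acetyl chloride F3. Stille acylation of F3 with commercial (Z)-1-ethoxy-2-(tributylstannyl)ethene under PdCl2(PPh3)2 (divalent palladium precatalyst), followed by acid-catalysed Z-to-E equilibration, should give 8-[(3E)-4-ethoxy-2-oxobut-3-enyl]-5,7-dimethoxy-3-(4-methoxyphenyl)chromen-4-one F4. Silylation as in step 4 gives 8-[(1Z,3E)-4-ethoxy-2-(trimethylsilyloxy)buta-1,3-dienyl]-5,7-dimethoxy-3-(4-methoxyphenyl)chromen-4-one F5. Cycloaddition with 7 as in step 5 gives 8-[cis-3-acetyl-4-ethoxy-6-(trimethylsilyloxy)cyclohexa-2,5-dien-1-yl]-5,7-dimethoxy-3-(4-methoxyphenyl)chromen-4-one F6, which loses ethanol to 9 and is hydrolysed to 10.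

Step 5. The twisted, doubly ortho-substituted aryl group may shield the nucleophilic diene terminus and slow the cycloaddition, so that hydrolysis of the silyl dienol ether back to 5 and polymerisation of the ynone compete. The fallback sets out from 3 and comes back at 11, forming the G-C8–D-C3' bond by Suzuki–Miyaura coupling instead of building ring B. Iodide 3 and commercial (5-acetyl-2-methoxyphenyl)boronic acid are coupled with Pd(OAc)2/SPhos and K3PO4 in toluene/H2O at 100 °C, conditions established for tri-ortho-substituted biaryls, to give 11 directly. No compound outside the list arises (F0), and steps 3 to 6 are bypassed.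

Step 7. α-Methoxylation of the ketone and oxidation or thallation of the electron-rich trimethoxy ring may compete with the aryl shift. The fallback sets out from 11 and comes back at 13 by a Willgerodt–Kindler reaction. Heating 11 with S8 and morpholine at 130 °C should give 8-[2-methoxy-5-(2-morpholin-4-yl-2-thioxoethyl)phenyl]-5,7-dimethoxy-3-(4-methoxyphenyl)chromen-4-one F7, and hydrolysis in aqueous H2SO4/AcOH at reflux gives 13. Any opening of the pyranone ring by morpholine leads to an enaminone of the kind that recloses to the isoflavone under these acidic conditions. This also removes thallium from the route.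

**Further compounds**

F1 | step 3 | tert-butyl 2-[5,7-dimethoxy-3-(4-methoxyphenyl)-4-oxochromen-8-yl]acetate | CC(C)(C)OC(=O)Cc1c(OC)cc(OC)c2c(=O)c(-c3ccc(OC)cc3)coc12
F2 | step 3 | 2-[5,7-dimethoxy-3-(4-methoxyphenyl)-4-oxochromen-8-yl]acetic acid | OC(=O)Cc1c(OC)cc(OC)c2c(=O)c(-c3ccc(OC)cc3)coc12
F3 | step 3 | 2-[5,7-dimethoxy-3-(4-methoxyphenyl)-4-oxochromen-8-yl]acetyl chloride | ClC(=O)Cc1c(OC)cc(OC)c2c(=O)c(-c3ccc(OC)cc3)coc12
F4 | step 3 | 8-[(3E)-4-ethoxy-2-oxobut-3-enyl]-5,7-dimethoxy-3-(4-methoxyphenyl)chromen-4-one | CCO/C=C/C(=O)Cc1c(OC)cc(OC)c2c(=O)c(-c3ccc(OC)cc3)coc12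
F5 | step 3 | 8-[(1Z,3E)-4-ethoxy-2-(trimethylsilyloxy)buta-1,3-dienyl]-5,7-dimethoxy-3-(4-methoxyphenyl)chromen-4-one | CCO/C=C/C(O[Si](C)(C)C)=C/c1c(OC)cc(OC)c2c(=O)c(-c3ccc(OC)cc3)coc12
F6 | step 3 | 8-[cis-3-acetyl-4-ethoxy-6-(trimethylsilyloxy)cyclohexa-2,5-dien-1-yl]-5,7-dimethoxy-3-(4-methoxyphenyl)chromen-4-one, racemic, one enantiomer drawn | CCO[C@@H]1C=C(O[Si](C)(C)C)[C@H](c2c(OC)cc(OC)c3c(=O)c(-c4ccc(OC)cc4)coc23)C=C1C(C)=O
F0 | step 5 | none | none
F7 | step 7 | 8-[2-methoxy-5-(2-morpholin-4-yl-2-thioxoethyl)phenyl]-5,7-dimethoxy-3-(4-methoxyphenyl)chromen-4-one | S=C(Cc1ccc(OC)c(-c2c(OC)cc(OC)c3c(=O)c(-c4ccc(OC)cc4)coc23)c1)N1CCOCC1
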